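## Retrosynthetic overview

1. The enal is made last: C3–CHO comes from palladium-catalysed formylation of the enol triflate of a 1-aryl-2-(acetoxymethyl)-2-tetralone; the final step removes two aryl silyl ethers.
2. Key step: the six-membered carbocycle is formed by a one-carbon ring expansion (1,2-aryl shift, Me3SiCHN2) of a trans-3-aryl-2-(acetoxymethyl)indan-1-one; the inserted CH2 becomes C4 and the old carbonyl becomes C3.
3. The five-membered ring is closed first, by intramolecular acyl–aryl coupling of an aldehyde onto the aryl bromide that marks C4a.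
4. The C1–C2 bond, the C1 stereocentre and the acetoxymethyl group come from one new organocascade: p-quinone methide (from a p-hydroxybenzhydrol) + acrolein + AcOH under chiral amine catalysis.
5. Both aryl rings come from catechol via 4-bromoguaiacol: lithiation between OMe and Br builds the fused ring (this fixes the 7-oxy-8-methoxy pattern), and Br–Li exchange gives the pendant ring.

Numbering used: C1 (aryl), C2 (CH2OAc), C3 (CHO), C4 (=CH), C7 (OH), C8 (OMe); the target is (1S,2R), trans. Assumption: the enamine 1,6-addition in step 5 follows the like (synclinal) topicity of enamine Michael additions.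

## Route

Step 1
Reactants: 1 catechol
Product: 2 guaiacol (2-methoxyphenol)
Conditions: MeI (1.0 eq), K2CO3 (1.0 eq), acetone, reflux
Reagents that add atoms: iodomethane CI
Why: Williamson mono-O-methylation of the symmetric diol with one equivalent of MeI; the monoether is separated from veratrole and unreacted catechol by distillation.

Step 2
Reactants: 2 guaiacol
Product: 3 4-bromo-2-methoxyphenol
Conditions: NBS (1.0 eq), MeCN, 0 °C
Reagents that add atoms: N-bromosuccinimide O=C1CCC(=O)N1Br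
Why: electrophilic aromatic bromination goes para to the free hydroxyl, the stronger director.

Step 3
Reactants: 3 4-bromo-2-methoxyphenol
Product: 6 6-bromo-2-methoxy-3-(triisopropylsilyloxy)benzaldehyde, via silyl ether 4 (not isolated), via aryllithium 5 (not isolated)
Conditions: NaH (1.0 eq), iPr3SiCl (1.0 eq), THF, 0 °C to rt; then LiN(iPr)2 (1.2 eq), −78 °C, 1 h; then DMF, −78 to 0 °C; H2O
Reagents that add atoms: chlorotriisopropylsilane CC(C)[Si](Cl)(C(C)C)C(C)C; N,N-dimethylformamide CN(C)C=O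
Why: in-flask O-silylation, then directed ortho-lithiation at the only C–H flanked by OMe and Br (the bulky silyl ether does not direct) and formylation with DMF; −78 °C prevents loss of LiBr to the aryne.

Step 4
Reactants: 3 4-bromo-2-methoxyphenol (1.15 eq); 6 6-bromo-2-methoxy-3-(triisopropylsilyloxy)benzaldehyde
Product: 8 [6-bromo-2-methoxy-3-(triisopropylsilyloxy)phenyl](4-hydroxy-3-methoxyphenyl)methanol (racemic), via dilithio phenolate 7 (not isolated)
Conditions: 3, n-BuLi (2.0 eq per 3), THF, −78 to −20 °C; then 6, −78 °C; H2O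
Reagents that add atoms: none
Why: deprotonation and Br–Li exchange give the lithium 4-lithiophenolate, whose 1,2-addition to the aldehyde gives the p-hydroxybenzhydrol; the carbinol configuration does not matter because the centre is ionised in step 5.

Step 5
Reactants: 8 [6-bromo-2-methoxy-3-(triisopropylsilyloxy)phenyl](4-hydroxy-3-methoxyphenyl)methanol; 9 acrolein (3 eq)
Product: 12 (2R,3S)-3-[6-bromo-2-methoxy-3-(triisopropylsilyloxy)phenyl]-2-formyl-3-[3-methoxy-4-(triisopropylsilyloxy)phenyl]propyl acetate, via quinone methide 10 (not isolated), via phenol aldehyde 11 (not isolated)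
Conditions: (R)-2-[diphenyl(trimethylsilyloxy)methyl]pyrrolidine (20 mol%), AcOH (10 eq), 4 Å MS, CH2Cl2, −20 °C to rt; then imidazole (15 eq), iPr3SiCl (3 eq), 0 °C to rt
Reagents that add atoms: acetic acid CC(=O)O; chlorotriisopropylsilane CC(C)[Si](Cl)(C(C)C)C(C)C
Why: Proposed new method: AcOH dehydrates 8 to p-quinone methide 10 and also adds as acetate to the acrolein–amine iminium ion (oxa-Michael), giving the β-acetoxy enamine directly; this enamine adds 1,6 to 10 from the face left open by the diphenyl(silyloxy)methyl group through the synclinal transition state of enamine Michael additions, which sets the diaryl carbon as 3S (later C1) and, provisionally, the α-carbon as 2R; rearomatisation drives the step and the α-branched product does not re-enter the cycle; the closest known reactions are the diarylprolinol silyl ether-catalysed 1,6-addition of aldehydes to preformed p-quinone methides and iminium–enamine organocascades; the phenol is silylated in the same flask and the minor diastereomer is removed by chromatography.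

Step 6
Reactants: 12 (2R,3S)-3-[6-bromo-2-methoxy-3-(triisopropylsilyloxy)phenyl]-2-formyl-3-[3-methoxy-4-(triisopropylsilyloxy)phenyl]propyl acetate
Product: 14 [(2S,3S)-4-methoxy-3-[3-methoxy-4-(triisopropylsilyloxy)phenyl]-1-oxo-5-(triisopropylsilyloxy)-2,3-dihydro-1H-inden-2-yl]methyl acetate (trans), via cis-indanone 13 (not isolated)
Conditions: Ir[dF(CF3)ppy]2(dtbbpy)PF6 (1 mol%), NiBr2(dme) (10 mol%), 4,4'-di-tert-butyl-2,2'-bipyridine (10 mol%), quinuclidine (10 mol%), K2CO3 (1.5 eq), 1,4-dioxane, blue LEDs, rt; filter, evaporate; then p-TsOH·H2O (0.2 eq), CHCl3, 40 °C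
Reagents that add atoms: none
Why: nickel/photoredox aldehyde C–H arylation by hydrogen-atom transfer, run intramolecularly, closes the five-membered ketone at the carbon that carried Br; acid-catalysed enolisation then equilibrates C2 to the favoured trans-2,3-disubstituted indanone without forming an enolate that would expel acetate, while C3 (S) is untouched.

Step 7
Reactants: 14 [(2S,3S)-4-methoxy-3-[3-methoxy-4-(triisopropylsilyloxy)phenyl]-1-oxo-5-(triisopropylsilyloxy)-2,3-dihydro-1H-inden-2-yl]methyl acetate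
Product: 16 [(1S,2S)-8-methoxy-1-[3-methoxy-4-(triisopropylsilyloxy)phenyl]-3-oxo-7-(triisopropylsilyloxy)-1,2,3,4-tetrahydronaphthalen-2-yl]methyl acetate, via silyl ketone 15 (not isolated)
Conditions: Me3SiCHN2 (1.5 eq), BF3·OEt2 (1.5 eq), CH2Cl2, −78 to −20 °C; then silica gel, wet CH2Cl2, rt
Reagents that add atoms: (trimethylsilyl)diazomethane C[Si](C)(C)C=[N+]=[N-]
Why: Tiffeneau–Demjanov-type one-carbon ring expansion: the diazo carbon adds to the BF3-activated ketone and the electron-rich aryl carbon (para to the silyloxy group) migrates in a 1,2-shift with loss of N2, much faster than the acetoxymethyl-bearing alkyl carbon, giving the 2-tetralone with both stereocentres retained; the C–Si group blocks a second homologation until it is removed on silica.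

Step 8
Reactants: 16 [(1S,2S)-8-methoxy-1-[3-methoxy-4-(triisopropylsilyloxy)phenyl]-3-oxo-7-(triisopropylsilyloxy)-1,2,3,4-tetrahydronaphthalen-2-yl]methyl acetate
Product: 17 [(1S,2S)-8-methoxy-1-[3-methoxy-4-(triisopropylsilyloxy)phenyl]-3-{[(trifluoromethyl)sulfonyl]oxy}-7-(triisopropylsilyloxy)-1,2-dihydronaphthalen-2-yl]methyl acetate
Conditions: Tf2O (1.2 eq), 2,6-di-tert-butyl-4-methylpyridine (1.5 eq), CH2Cl2, −78 to 0 °C
Reagents that add atoms: trifluoromethanesulfonic anhydride O=S(=O)(OS(=O)(=O)C(F)(F)F)C(F)(F)F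
Why: enol triflate formation from a 2-tetralone under non-enolate conditions gives the arene-conjugated C3=C4 isomer and leaves the β-acetoxy C2 centre untouched.

Step 9
Reactants: 17 [(1S,2S)-8-methoxy-1-[3-methoxy-4-(triisopropylsilyloxy)phenyl]-3-{[(trifluoromethyl)sulfonyl]oxy}-7-(triisopropylsilyloxy)-1,2-dihydronaphthalen-2-yl]methyl acetate
Product: 18 [(1S,2R)-3-formyl-8-methoxy-1-[3-methoxy-4-(triisopropylsilyloxy)phenyl]-7-(triisopropylsilyloxy)-1,2-dihydronaphthalen-2-yl]methyl acetate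
Conditions: Pd(PPh3)4 (5 mol%), LiCl (3 eq), CO (3 atm), Bu3SnH (1.2 eq, syringe pump), THF, 50 °C
Reagents that add atoms: carbon monoxide [C-]#[O+]
Why: Stille-type palladium-catalysed reductive carbonylation (formylation) of the vinyl triflate by oxidative addition, CO insertion and hydride transfer from tin, under neutral conditions that spare the γ-acetoxy enal.

Step 10
Reactants: 18 [(1S,2R)-3-formyl-8-methoxy-1-[3-methoxy-4-(triisopropylsilyloxy)phenyl]-7-(triisopropylsilyloxy)-1,2-dihydronaphthalen-2-yl]methyl acetate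
Product: 19 [(1S,2R)-3-formyl-7-hydroxy-1-(4-hydroxy-3-methoxyphenyl)-8-methoxy-1,2-dihydronaphthalen-2-yl]methyl acetate (target)
Conditions: Bu4NF (2.5 eq), AcOH (3 eq), THF, 0 °C
Reagents that add atoms: none
Why: fluoride desilylation of both aryl silyl ethers; the AcOH buffer keeps the phenols protonated so the alkyl acetate and the enal survive.

## Compound list

1 | catechol | Oc1ccccc1O | starting material
2 | guaiacol | COc1ccccc1O | intermediate
3 | 4-bromo-2-methoxyphenol | COc1cc(Br)ccc1O | intermediate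
4 | (4-bromo-2-methoxyphenoxy)triisopropylsilane | COc1cc(Br)ccc1O[Si](C(C)C)(C(C)C)C(C)C | intermediate
5 | [6-bromo-2-methoxy-3-(triisopropylsilyloxy)phenyl]lithium | COc1c([Li])c(Br)ccc1O[Si](C(C)C)(C(C)C)C(C)C | intermediate
6 | 6-bromo-2-methoxy-3-(triisopropylsilyloxy)benzaldehyde | COc1c(C=O)c(Br)ccc1O[Si](C(C)C)(C(C)C)C(C)C | intermediate
7 | lithium 4-lithio-2-methoxyphenolate | [Li]Oc1ccc([Li])cc1OC | intermediate
8 | [6-bromo-2-methoxy-3-(triisopropylsilyloxy)phenyl](4-hydroxy-3-methoxyphenyl)methanol (racemic) | COc1cc(C(O)c2c(Br)ccc(O[Si](C(C)C)(C(C)C)C(C)C)c2OC)ccc1O | intermediate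
9 | acrolein | C=CC=O | starting material
10 | 4-{[6-bromo-2-methoxy-3-(triisopropylsilyloxy)phenyl]methylidene}-2-methoxycyclohexa-2,5-dien-1-one (E/Z mixture) | COC1=CC(=Cc2c(Br)ccc(O[Si](C(C)C)(C(C)C)C(C)C)c2OC)C=CC1=O | intermediate
11 | (2R,3S)-3-[6-bromo-2-methoxy-3-(triisopropylsilyloxy)phenyl]-2-formyl-3-(4-hydroxy-3-methoxyphenyl)propyl acetate | COc1cc([C@@H](c2c(Br)ccc(O[Si](C(C)C)(C(C)C)C(C)C)c2OC)[C@@H](C=O)COC(C)=O)ccc1O | intermediate
12 | (2R,3S)-3-[6-bromo-2-methoxy-3-(triisopropylsilyloxy)phenyl]-2-formyl-3-[3-methoxy-4-(triisopropylsilyloxy)phenyl]propyl acetate | COc1cc([C@@H](c2c(Br)ccc(O[Si](C(C)C)(C(C)C)C(C)C)c2OC)[C@@H](C=O)COC(C)=O)ccc1O[Si](C(C)C)(C(C)C)C(C)C | intermediate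
13 | [(2R,3S)-4-methoxy-3-[3-methoxy-4-(triisopropylsilyloxy)phenyl]-1-oxo-5-(triisopropylsilyloxy)-2,3-dihydro-1H-inden-2-yl]methyl acetate (cis) | COc1cc([C@H]2c3c(ccc(O[Si](C(C)C)(C(C)C)C(C)C)c3OC)C(=O)[C@H]2COC(C)=O)ccc1O[Si](C(C)C)(C(C)C)C(C)C | intermediate
14 | [(2S,3S)-4-methoxy-3-[3-methoxy-4-(triisopropylsilyloxy)phenyl]-1-oxo-5-(triisopropylsilyloxy)-2,3-dihydro-1H-inden-2-yl]methyl acetate (trans) | COc1cc([C@H]2c3c(ccc(O[Si](C(C)C)(C(C)C)C(C)C)c3OC)C(=O)[C@@H]2COC(C)=O)ccc1O[Si](C(C)C)(C(C)C)C(C)C | intermediate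
15 | [(1S,2S)-8-methoxy-1-[3-methoxy-4-(triisopropylsilyloxy)phenyl]-3-oxo-7-(triisopropylsilyloxy)-4-(trimethylsilyl)-1,2,3,4-tetrahydronaphthalen-2-yl]methyl acetate (C4 epimers) | COc1cc([C@H]2c3c(ccc(O[Si](C(C)C)(C(C)C)C(C)C)c3OC)C([Si](C)(C)C)C(=O)[C@@H]2COC(C)=O)ccc1O[Si](C(C)C)(C(C)C)C(C)C | intermediate
16 | [(1S,2S)-8-methoxy-1-[3-methoxy-4-(triisopropylsilyloxy)phenyl]-3-oxo-7-(triisopropylsilyloxy)-1,2,3,4-tetrahydronaphthalen-2-yl]methyl acetate | COc1cc([C@H]2c3c(ccc(O[Si](C(C)C)(C(C)C)C(C)C)c3OC)CC(=O)[C@@H]2COC(C)=O)ccc1O[Si](C(C)C)(C(C)C)C(C)C | intermediate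
17 | [(1S,2S)-8-methoxy-1-[3-methoxy-4-(triisopropylsilyloxy)phenyl]-3-{[(trifluoromethyl)sulfonyl]oxy}-7-(triisopropylsilyloxy)-1,2-dihydronaphthalen-2-yl]methyl acetate | COc1cc([C@H]2c3c(ccc(O[Si](C(C)C)(C(C)C)C(C)C)c3OC)C=C(OS(=O)(=O)C(F)(F)F)[C@@H]2COC(C)=O)ccc1O[Si](C(C)C)(C(C)C)C(C)C | intermediate
18 | [(1S,2R)-3-formyl-8-methoxy-1-[3-methoxy-4-(triisopropylsilyloxy)phenyl]-7-(triisopropylsilyloxy)-1,2-dihydronaphthalen-2-yl]methyl acetate | COc1cc([C@H]2c3c(ccc(O[Si](C(C)C)(C(C)C)C(C)C)c3OC)C=C(C=O)[C@@H]2COC(C)=O)ccc1O[Si](C(C)C)(C(C)C)C(C)C | intermediate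
19 | [(1S,2R)-3-formyl-7-hydroxy-1-(4-hydroxy-3-methoxyphenyl)-8-methoxy-1,2-dihydronaphthalen-2-yl]methyl acetate | COc1cc([C@H]2c3c(ccc(O)c3OC)C=C(C=O)[C@@H]2COC(C)=O)ccc1O | target

## Step count and risks

Total steps: 10. Longest linear sequence: 10 (1 to 19; compound 3 is used again in step 4).

Steps most likely to fail:

**Step 5 (new organocascade).** Risks are slow attack on the di-ortho-substituted quinone methide carbon, competing oxa-Michael partners, and the unproven sense and level of diastereocontrol. The fallback uses known chemistry, sets out from 6 (and from 4, isolated in this variant) and comes back at 14.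
- Wittig reaction of 6 with Ph3P=CHCHO (toluene, 80 °C) gives (E)-3-[6-bromo-2-methoxy-3-(triisopropylsilyloxy)phenyl]prop-2-enal F1.
- Silyl ether 4, treated with n-BuLi, then B(OiPr)3 and aqueous acid, gives [3-methoxy-4-(triisopropylsilyloxy)phenyl]boronic acid F2.
- Hayashi–Miyaura asymmetric 1,4-addition of F2 to F1 ([Rh(C2H4)2Cl]2, chiral bicyclo[2.2.2]octadiene ligand of the enantiomeric series that gives the 3S product, KOH, dioxane/H2O, 30 °C) gives (3S)-3-[6-bromo-2-methoxy-3-(triisopropylsilyloxy)phenyl]-3-[3-methoxy-4-(triisopropylsilyloxy)phenyl]propanal F3.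
- Cyclisation of F3 under the nickel/photoredox conditions of step 6 gives (3S)-4-methoxy-3-[3-methoxy-4-(triisopropylsilyloxy)phenyl]-5-(triisopropylsilyloxy)-2,3-dihydro-1H-inden-1-one F4.
- Aldol reaction of the lithium enolate of F4 (LiN(SiMe3)2, THF, −78 °C) with monomeric formaldehyde, anti to the aryl group, gives (2S,3S)-2-(hydroxymethyl)-4-methoxy-3-[3-methoxy-4-(triisopropylsilyloxy)phenyl]-5-(triisopropylsilyloxy)-2,3-dihydro-1H-inden-1-one F5.
- Ac2O in pyridine then gives 14.

**Step 6 (acyl–aryl ring closure and C2 equilibration).** Risks are hydrogen abstraction at the diarylmethine C–H, loss of acetate from the β-acetoxy aldehyde, and slow acid epimerisation. The fallback sets out from 12 and comes back at 14 (through 13).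
- Takai–Lombardo methylenation of 12 (Zn, CH2Br2, TiCl4, THF, 0 °C) gives (2R,3S)-3-[6-bromo-2-methoxy-3-(triisopropylsilyloxy)phenyl]-2-ethenyl-3-[3-methoxy-4-(triisopropylsilyloxy)phenyl]propyl acetate F6.
- A 5-exo Heck cyclisation (Pd(OAc)2, PPh3, Ag2CO3, MeCN, 70 °C) gives [(1S,2S)-7-methoxy-1-[3-methoxy-4-(triisopropylsilyloxy)phenyl]-3-methylidene-6-(triisopropylsilyloxy)-2,3-dihydro-1H-inden-2-yl]methyl acetate F7.
- Ozonolysis (O3, CH2Cl2, −78 °C, then Me2S) gives cis-indanone 13, which the p-TsOH equilibration of step 6 converts into 14.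

**Step 7 (ring expansion).** Risks are sluggish addition to the electron-rich aryl ketone, epoxide formation, and partial C2 epimerisation of tetralone 16 on handling. The fallback sets out from 14 and comes back at 16.
- Takai–Lombardo methylenation of 14 gives [(1S,2R)-7-methoxy-1-[3-methoxy-4-(triisopropylsilyloxy)phenyl]-3-methylidene-6-(triisopropylsilyloxy)-2,3-dihydro-1H-inden-2-yl]methyl acetate F8.
- Koser's reagent PhI(OH)OTs in 95% MeOH at 0 °C then effects an oxidative ring expansion: trivalent iodine adds to the exocyclic CH2, the aryl carbon shifts 1,2 onto it as iodobenzene leaves, and hydrolysis of the oxocarbenium ion gives 16.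

Further compounds
F1 | step 5 | (E)-3-[6-bromo-2-methoxy-3-(triisopropylsilyloxy)phenyl]prop-2-enal | O=C/C=C/c1c(Br)ccc(O[Si](C(C)C)(C(C)C)C(C)C)c1OC
F2 | step 5 | [3-methoxy-4-(triisopropylsilyloxy)phenyl]boronic acid | COc1cc(B(O)O)ccc1O[Si](C(C)C)(C(C)C)C(C)C
F3 | step 5 | (3S)-3-[6-bromo-2-methoxy-3-(triisopropylsilyloxy)phenyl]-3-[3-methoxy-4-(triisopropylsilyloxy)phenyl]propanal | COc1cc([C@@H](c2c(Br)ccc(O[Si](C(C)C)(C(C)C)C(C)C)c2OC)CC=O)ccc1O[Si](C(C)C)(C(C)C)C(C)C
F4 | step 5 | (3S)-4-methoxy-3-[3-methoxy-4-(triisopropylsilyloxy)phenyl]-5-(triisopropylsilyloxy)-2,3-dihydro-1H-inden-1-one | COc1cc([C@H]2c3c(ccc(O[Si](C(C)C)(C(C)C)C(C)C)c3OC)C(=O)C2)ccc1O[Si](C(C)C)(C(C)C)C(C)C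
F5 | step 5 | (2S,3S)-2-(hydroxymethyl)-4-methoxy-3-[3-methoxy-4-(triisopropylsilyloxy)phenyl]-5-(triisopropylsilyloxy)-2,3-dihydro-1H-inden-1-one | COc1cc([C@H]2c3c(ccc(O[Si](C(C)C)(C(C)C)C(C)C)c3OC)C(=O)[C@@H]2CO)ccc1O[Si](C(C)C)(C(C)C)C(C)C
F6 | step 6 | (2R,3S)-3-[6-bromo-2-methoxy-3-(triisopropylsilyloxy)phenyl]-2-ethenyl-3-[3-methoxy-4-(triisopropylsilyloxy)phenyl]propyl acetate | COc1cc([C@@H](c2c(Br)ccc(O[Si](C(C)C)(C(C)C)C(C)C)c2OC)[C@@H](C=C)COC(C)=O)ccc1O[Si](C(C)C)(C(C)C)C(C)C
F7 | step 6 | [(1S,2S)-7-methoxy-1-[3-methoxy-4-(triisopropylsilyloxy)phenyl]-3-methylidene-6-(triisopropylsilyloxy)-2,3-dihydro-1H-inden-2-yl]methyl acetate | COc1cc([C@H]2c3c(ccc(O[Si](C(C)C)(C(C)C)C(C)C)c3OC)C(=C)[C@H]2COC(C)=O)ccc1O[Si](C(C)C)(C(C)C)C(C)C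
F8 | step 7 | [(1S,2R)-7-methoxy-1-[3-methoxy-4-(triisopropylsilyloxy)phenyl]-3-methylidene-6-(triisopropylsilyloxy)-2,3-dihydro-1H-inden-2-yl]methyl acetate | COc1cc([C@H]2c3c(ccc(O[Si](C(C)C)(C(C)C)C(C)C)c3OC)C(=C)[C@@H]2COC(C)=O)ccc1O[Si](C(C)C)(C(C)C)C(C)C
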